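**Retrosynthetic overview**

1. Skeleton: aryl bromide 1 and C18 dibromide 2 are joined (through Grignard reagent 3) to bromide 4; 4 and 3-bromothiophene 5 are joined (through Grignard reagent 6) to thiophene 7; lithiation (8) and CO2 give thiophene acid 9.
2. Key disconnection: C1–C5 of the acid, with the (E)-C3=C4 bond and the C4 methyl, is the thiophene ring of 9. Dissolving-metal reduction destroys the aromatic ring and opens it at C2–S (thiol 10); after S-methylation (11) it removes sulfur, so the cis relationship in the ring becomes CH3 cis to C2 in acid 12.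
3. C2 stereocentre: set last, by methylation of the enediolate 13 of 12 inside a chiral lithium amide aggregate, giving target 14.
4. Rings: none is formed; the benzene ring is bought and kept, the thiophene ring is bought and opened in step 4.

Assumptions: 2 is bought as a catalogue chemical; in step 5 the (R,R)-tetramine is taken to give the (S)-acid, as it does with arylacetic acids (the (S,S)-amine would be used if a test run showed the opposite sense).

**Route**

Step 1
Reactants: 1 1-(benzyloxy)-4-bromobenzene; 2 1,18-dibromooctadecane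
Product: 4 1-(benzyloxy)-4-(18-bromooctadecyl)benzene, via aryl Grignard reagent 3 (not isolated)
Conditions: Mg, THF, 45 °C; then added to 2 (3 equiv), Li2CuCl4 (3 mol %), THF–NMP, 0 °C → rt
Reagents that add atoms: none
Why: Copper-catalysed coupling of an aryl Grignard reagent with a primary alkyl bromide (Kochi type); the threefold excess of the symmetric dibromide keeps the reaction at mono-arylation, the benzyl ether is inert, and no stereocentre is formed.

Step 2
Reactants: 4 1-(benzyloxy)-4-(18-bromooctadecyl)benzene; 5 3-bromothiophene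
Product: 7 3-{18-[4-(benzyloxy)phenyl]octadecyl}thiophene, via alkyl Grignard reagent 6 (not isolated)
Conditions: Mg (I2), THF, 50 °C; then 5 (1.3 equiv), NiCl2(dppp) (1 mol %; dppp = 1,3-bis(diphenylphosphino)propane), THF, 0 → 50 °C
Reagents that add atoms: none
Why: Kumada–Corriu coupling, the standard entry to 3-alkylthiophenes; the chelating phosphine suppresses β-hydride elimination of the primary alkyl group and no stereocentre is formed.

Step 3
Reactants: 7 3-{18-[4-(benzyloxy)phenyl]octadecyl}thiophene
Product: 9 4-{18-[4-(benzyloxy)phenyl]octadecyl}thiophene-2-carboxylic acid, via thienyllithium 8 (not isolated)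
Conditions: LDA (1.2 equiv), THF, −78 °C, 1 h; CO2 (g), −78 °C → rt; 1 M HCl
Reagents that add atoms: carbon dioxide, O=C=O
Why: Deprotonation–carboxylation; the hindered amide base removes the α-proton at C5, remote from the alkyl group (the usual outcome for 3-alkylthiophenes), the thienyllithium adds to CO2, and the benzylic ether protons are untouched at −78 °C.

Step 4
Reactants: 9 4-{18-[4-(benzyloxy)phenyl]octadecyl}thiophene-2-carboxylic acid
Product: 12 (3E)-22-(4-hydroxyphenyl)-4-methyldocos-3-enoic acid, via ring-opened thiol acid 10 (not isolated), via allyl methyl sulfide 11 (not isolated)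
Conditions: Li (8 equiv), NH3–THF (3:1), −78 → −33 °C, 1 h; NH4Cl (7 equiv, to colourless); MeI (1.1 equiv), −78 → −33 °C, 30 min; Li (ca. 5 equiv, to persistent blue), −78 °C, 30 min; NH4Cl; NH3 evaporated; 1 M HCl
Reagents that add atoms: none
Why: Proposed new method: a one-flask extension of the Birch reduction of thiophene-2-carboxylic acids (closest known reaction type, which with excess Li is reported to give (Z)-5-sulfanylalk-3-enoic acids), in which four electrons take the carboxylate through the 2,5-dihydrothiophene to the acyclic thiolate/dienediolate by cleavage of the C2–S bond next to the carboxylate, so CH2S and C2 stay cis on the new C3=C4 bond as they were in the ring; NH4Cl then protonates the dienediolate kinetically at C2, the thiolate is the best nucleophile left for MeI (S-alkylation in liquid ammonia), and fresh Li cleaves the allyl–S bond of 11 (dissolving-metal hydrogenolysis of allyl sulfides) to a 2-substituted allyl anion that keeps its geometry and is protonated by NH3 at the unsubstituted terminus, leaving CH3 cis to C2, which is the (E)-alkene; the same metal removes the benzyl group as toluene, and the phenoxide, the carboxylate and the isolated alkene are not reduced; no stereocentre is formed.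

Step 5
Reactants: 12 (3E)-22-(4-hydroxyphenyl)-4-methyldocos-3-enoic acid
Product: 14 (2S,3E)-22-(4-hydroxyphenyl)-2,4-dimethyldocos-3-enoic acid, via trilithium dienediolate 13 (not isolated)
Conditions: (R,R)-N,N′-bis(1-phenyl-2-piperidin-1-ylethyl)propane-1,3-diamine (1.05 equiv), n-BuLi (5.1 equiv), THF, 0 °C, 30 min; MeI (1.2 equiv), −78 °C, 3 h; MeOH, then 1 M HCl (amine recovered from the acid washings)
Reagents that add atoms: iodomethane, CI
Why: Enantioselective alkylation of a carboxylic acid enediolate held in a mixed aggregate with a C2-symmetric chiral dilithium amide (traceless-auxiliary alkylation, known for arylacetic and β,γ-unsaturated acids); the dienediolate of 12 takes MeI at C2 (the γ-carbon is fully substituted) on the face left open by the aggregate, which sets the (S) centre directly, the C3=C4 geometry is not touched, and the lithium phenoxide is too unreactive towards MeI at −78 °C to be O-methylated.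

**Compound list**

1 | 1-(benzyloxy)-4-bromobenzene | Brc1ccc(OCc2ccccc2)cc1 | starting material
2 | 1,18-dibromooctadecane | BrCCCCCCCCCCCCCCCCCCBr | starting material
3 | [4-(benzyloxy)phenyl]magnesium bromide | Br[Mg]c1ccc(OCc2ccccc2)cc1 | intermediate (not isolated)
4 | 1-(benzyloxy)-4-(18-bromooctadecyl)benzene | BrCCCCCCCCCCCCCCCCCCc1ccc(OCc2ccccc2)cc1 | intermediate
5 | 3-bromothiophene | Brc1ccsc1 | starting material
6 | {18-[4-(benzyloxy)phenyl]octadecyl}magnesium bromide | Br[Mg]CCCCCCCCCCCCCCCCCCc1ccc(OCc2ccccc2)cc1 | intermediate (not isolated)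
7 | 3-{18-[4-(benzyloxy)phenyl]octadecyl}thiophene | c1cc(CCCCCCCCCCCCCCCCCCc2ccc(OCc3ccccc3)cc2)cs1 | intermediate
8 | (4-{18-[4-(benzyloxy)phenyl]octadecyl}thiophen-2-yl)lithium | [Li]c1cc(CCCCCCCCCCCCCCCCCCc2ccc(OCc3ccccc3)cc2)cs1 | intermediate (not isolated)
9 | 4-{18-[4-(benzyloxy)phenyl]octadecyl}thiophene-2-carboxylic acid | OC(=O)c1cc(CCCCCCCCCCCCCCCCCCc2ccc(OCc3ccccc3)cc2)cs1 | intermediate
10 | (3Z)-22-(4-hydroxyphenyl)-4-(sulfanylmethyl)docos-3-enoic acid (present as its salts) | OC(=O)C/C=C(\CS)CCCCCCCCCCCCCCCCCCc1ccc(O)cc1 | intermediate (not isolated)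
11 | (3Z)-22-(4-hydroxyphenyl)-4-[(methylsulfanyl)methyl]docos-3-enoic acid (present as its salts) | OC(=O)C/C=C(\CSC)CCCCCCCCCCCCCCCCCCc1ccc(O)cc1 | intermediate (not isolated)
12 | (3E)-22-(4-hydroxyphenyl)-4-methyldocos-3-enoic acid | OC(=O)C/C=C(\C)CCCCCCCCCCCCCCCCCCc1ccc(O)cc1 | intermediate
13 | trilithium salt of 12 (phenoxide and C1/C2 enediolate) | [Li]OC(O[Li])=C/C=C(\C)CCCCCCCCCCCCCCCCCCc1ccc(O[Li])cc1 | intermediate (not isolated)
14 | (2S,3E)-22-(4-hydroxyphenyl)-2,4-dimethyldocos-3-enoic acid | C/C(=C\[C@H](C)C(=O)O)CCCCCCCCCCCCCCCCCCc1ccc(O)cc1 | target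

**Step count and risks**

Total steps: 5. Longest linear sequence: 5 (1 → 4 → 7 → 9 → 12 → 14).

Steps most likely to fail, most risky first:

Step 4. Three operations share one flask. The ring opening may stop at the 2,5-dihydrothiophene acid, and some phenoxide may be O-methylated. The allyl anion may also be protonated in part at C3, which gives the 4-methylidene isomer, hard to separate from 12. The fallback leaves the route at bromide 4 and gives up the thiophene. 2,3-Dihydrofuran is lithiated (t-BuLi, THF, −78 → 0 °C) to 5-lithio-2,3-dihydrofuran F1, which is alkylated by 4 to 5-{18-[4-(benzyloxy)phenyl]octadecyl}-2,3-dihydrofuran F2. Nickel-catalysed Grignard ring opening of this cyclic enol ether (MeMgBr, NiCl2(PPh3)2, toluene, 80 °C) replaces the vinylic C–O bond by C–CH3 with retention and gives (3E)-22-[4-(benzyloxy)phenyl]-4-methyldocos-3-en-1-ol F3. Oxidation (TEMPO, PhI(OAc)2, MeCN–H2O) gives (3E)-22-[4-(benzyloxy)phenyl]-4-methyldocos-3-enoic acid F4. Li in NH3–THF at −78 °C then removes the benzyl group and the route is rejoined at 12.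

Step 5. Methyl iodide is the least selective electrophile in this type of alkylation, the extra lithium phenoxide may disturb the chiral aggregate, and the sense of induction rests on analogy. The fallback sets out from 12 and uses a covalent auxiliary. PivCl (2.2 equiv) and Et3N in THF at −20 °C give pivalic (3E)-4-methyl-22-[4-(pivaloyloxy)phenyl]docos-3-enoic anhydride F5. Adding (4S)-4-benzyl-1,3-oxazolidin-2-one and LiCl gives (4S)-4-benzyl-3-{(3E)-4-methyl-22-[4-(pivaloyloxy)phenyl]docos-3-enoyl}-1,3-oxazolidin-2-one F6. Evans alkylation (NaN(SiMe3)2, MeI, THF, −78 °C; the electrophile enters anti to the benzyl group of the Z-enolate) gives (4S)-4-benzyl-3-{(2S,3E)-2,4-dimethyl-22-[4-(pivaloyloxy)phenyl]docos-3-enoyl}-1,3-oxazolidin-2-one F7. LiOH and H2O2 in THF–H2O (0 °C → rt) cleave the auxiliary and the aryl pivalate, and the route is rejoined at 14.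

Step 3. A few per cent of metalation at C2 of the thiophene, or at the benzylic ether, would carry an inseparable regioisomeric acid into the key step. The fallback sets out from 4 and forms the ring–chain bond on a thiophene that already carries the carboxyl group. Zinc insertion (Zn dust, LiCl, THF, 50 °C) gives {18-[4-(benzyloxy)phenyl]octadecyl}zinc bromide F8. Negishi coupling with bought methyl 4-bromothiophene-2-carboxylate (Pd(OAc)2, SPhos, THF, rt → 50 °C) gives methyl 4-{18-[4-(benzyloxy)phenyl]octadecyl}thiophene-2-carboxylate F9. LiOH in THF–MeOH–H2O then rejoins the route at 9.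

**Further compounds**

F1 | step 4 | 5-lithio-2,3-dihydrofuran | [Li]C1=CCCO1
F2 | step 4 | 5-{18-[4-(benzyloxy)phenyl]octadecyl}-2,3-dihydrofuran | C1COC(=C1)CCCCCCCCCCCCCCCCCCc1ccc(OCc2ccccc2)cc1
F3 | step 4 | (3E)-22-[4-(benzyloxy)phenyl]-4-methyldocos-3-en-1-ol | OCC/C=C(\C)CCCCCCCCCCCCCCCCCCc1ccc(OCc2ccccc2)cc1
F4 | step 4 | (3E)-22-[4-(benzyloxy)phenyl]-4-methyldocos-3-enoic acid | OC(=O)C/C=C(\C)CCCCCCCCCCCCCCCCCCc1ccc(OCc2ccccc2)cc1
F5 | step 5 | pivalic (3E)-4-methyl-22-[4-(pivaloyloxy)phenyl]docos-3-enoic anhydride | CC(C)(C)C(=O)OC(=O)C/C=C(\C)CCCCCCCCCCCCCCCCCCc1ccc(OC(=O)C(C)(C)C)cc1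
F6 | step 5 | (4S)-4-benzyl-3-{(3E)-4-methyl-22-[4-(pivaloyloxy)phenyl]docos-3-enoyl}-1,3-oxazolidin-2-one | O=C1OC[C@H](Cc2ccccc2)N1C(=O)C/C=C(\C)CCCCCCCCCCCCCCCCCCc1ccc(OC(=O)C(C)(C)C)cc1
F7 | step 5 | (4S)-4-benzyl-3-{(2S,3E)-2,4-dimethyl-22-[4-(pivaloyloxy)phenyl]docos-3-enoyl}-1,3-oxazolidin-2-one | O=C1OC[C@H](Cc2ccccc2)N1C(=O)[C@@H](C)/C=C(\C)CCCCCCCCCCCCCCCCCCc1ccc(OC(=O)C(C)(C)C)cc1
F8 | step 3 | {18-[4-(benzyloxy)phenyl]octadecyl}zinc bromide | Br[Zn]CCCCCCCCCCCCCCCCCCc1ccc(OCc2ccccc2)cc1
F9 | step 3 | methyl 4-{18-[4-(benzyloxy)phenyl]octadecyl}thiophene-2-carboxylate | COC(=O)c1cc(CCCCCCCCCCCCCCCCCCc2ccc(OCc3ccccc3)cc2)cs1
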